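**The problem**

The target is an all-catechin trimer. Three (2R,3S)-flavan-3-ol units are joined by two aryl–C(sp3) bonds: C4 of the top unit to C8 of the middle unit, and C4 of the middle unit to C6 of the bottom unit. There are eight stereocentres, and in each extended unit the C4 aryl group is trans to the 3-hydroxyl and cis to the 2-aryl group. C2 and C3 of the bottom and top units can be taken from (+)-catechin, and C4 of the top unit follows from its own C3 substituent when a C4 cation is captured by an arene. The middle unit is the hard part: as a catechin monomer it would have to act as an electrophile at C4 and later as a nucleophile at C8, which invites self-condensation, and its bond to the bottom unit must go to C6, the less reactive of the two free positions of ring A. Built from scratch, the middle unit has only one independent stereocentre, C2, because a syn addition across a C3=C4 double bond on the face away from the 2-aryl group fixes C3 and C4 together. Both interflavan bonds are doubly benzylic and heterolyse in acid, C2 can epimerise in base through ring opening, and the twelve phenols are air-sensitive, so the skeleton has to be carried as benzyl ethers and released at the end by neutral hydrogenolysis. The enabling feature is C4 of the middle unit: it is bonded to C4a of its own ring A and to C6 of ring A of the bottom unit, two 2,4,6-trioxygenated aryl carbons, so a carbinol at this carbon that also carries a styryl group ionises under very mild acid to a cation reaching C2, and O1 on C8a sits ortho to C4a within reach of that terminus.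

**Retrosynthesis**

Target 20 is traced back to the fully protected trimer 19 by cutting fourteen O–benzyl bonds and two aryl C–Br bonds. One neutral hydrogenolysis removes all of them, so no acid or base touches the free oligomer. Mixed protecting groups would need several late steps on an acid-labile polyphenol.

Trimer 19 is cut at the bond from C4 of the top unit to C8 of the middle unit, giving the dimeric nucleophile 17 and the C4-activated catechin 18. This cut is preferred to a de novo construction of the top unit because (+)-catechin 1 already supplies C2 and C3, and the C3 substituent steers the arene to the trans face of the C4 cation. Electrophile 18 keeps a bromine at C8, so it cannot act as a nucleophile, and it comes in one step from bromide 4, which also serves the bottom unit. The forward reaction must pick C8 of the middle unit; the bottom unit of 17 has no free ring A position.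

Dimer 17 is cut at C3–O and C4–H of the middle unit, leading to the 4-aryl-flav-3-ene 15. Hydroboration is the one addition that delivers hydrogen to C4 and oxygen to C3 on the same face, which is what the 3,4-trans arrangement requires. Stepwise routes through a C4 cation would place the hydrogen anti to the C3 oxygen and give the wrong C4 epimer. Flavene 15 has one stereocentre in the middle unit instead of three.

Flavene 15 is cut at O1–C2 of the middle unit, leading to the open-chain tertiary allylic alcohol 14 with a free phenol. This is the stereodefining cut. It is preferred to cutting C4–C4a or C2–C3 because ionisation of 14 is uniquely easy and the ring closure needs no reagent beyond a chiral acid. The forward step must choose one face of C2 under catalyst control, since the substrate stereocentres are remote.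

Carbinol 14 comes from its allyl ether 13, which is cut at the bond between the carbinol carbon and C6 of the bottom unit, giving the aryl iodide 5 and the chalcone 10. The neighbouring cut, between the carbinol carbon and ring A of the middle unit, would need an acyl group on C6 of a polybenzylated catechin, and the Lewis acids for that acylation strip benzyl ethers. An iodine at C6 is introduced by simple electrophilic substitution and exchanged selectively beside the C8 bromine. The allyl ether is chosen because it is removed by palladium without acid; an acetal would need acid that ionises the carbinol too early.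

Chalcone 10 is cut at its Cα=Cβ bond into the acetophenone 8 and the aldehyde 9. Acetophenone 8 goes back through 7 to 2,4,6-trihydroxyacetophenone 6, which already carries the acetyl group and the future O1 in the right place. Its ring is symmetric about the acetyl group, so it has a single kind of ortho hydroxyl to close the ring.

Iodide 5 goes back through bromide 4 and the benzyl ethers 3 and 2 to (+)-catechin 1. The order is fixed by reactivity: C8 is halogenated first and C6 second, so the blocking bromine lands on C8 and the exchangeable iodine on C6.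

**Roads not taken**

Alternative 1: The top unit is also built as a flavene, and both C3–O/C4–H pairs are cut at once, leading to the bis(4-aryl-flav-3-ene) A1. In the forward direction a double hydroboration–oxidation would give the tridecabenzyl trimer A2 with free 3-hydroxyls in the top and middle units, relaying four stereocentres in one operation.
- Merits: the logic is uniform, and the top-to-middle bond is fixed by construction, so no cation/arene union with its C6/C8 question is needed; in that respect it is better than the chosen plan.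
- Weak points: A1 needs two catalyst-controlled C2 centres instead of one, and the second cyclisation precursor must be assembled on C8 of the middle ring A, where the C6/C8 choice returns at an earlier and less forgiving stage. Two very hindered trisubstituted alkenes must each be hydroborated on the correct face.
- Comparison: the chosen plan takes the whole top unit, three stereocentres included, from (+)-catechin 1 in two operations (18, then the union to 19), and asks catalyst control for a single centre.

Alternative 2: The bottom unit is cut at C4–C4a, leading to the epoxy aryl ether A3 on a symmetric phloroglucinol ring that already carries the top and middle units. A Lewis acid would open the terminal epoxide at its CH2 carbon by attack of either ortho carbon and give the tetradecabenzyl trimer A4 with a free 3-hydroxyl in the bottom unit.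
- Merits: the two ortho carbons are equivalent, so the middle-to-bottom bond needs no blocking group; here it is cleaner than the chosen plan, which spends a bromination and carries the halogen to the end.
- Weak points: the bottom unit is plain catechin, yet A3 requires its C2 and C3 to be made again as an enantiopure epoxy ether. The ring closure uses a strong Lewis acid on a substrate with two acid-labile interflavan bonds and fourteen benzyl ethers, and the 6-endo opening at the primary carbon competes with 5-exo opening at the secondary one.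
- Comparison: the most fragile step falls last, on the most valuable intermediate. The chosen plan brings the bottom unit intact from (+)-catechin 1 and closes its only new ring on a dimer-sized substrate under a catalytic acid at low temperature.

Alternative 3: The top unit is cut at C4–C4a and at the O1–C2 lactone bond, leading to the β-ketoester A5 on C8 of a protected catechin and to phloroglucinol A6. Acid-promoted Pechmann condensation would give the coumarin A7.
- Merits: the C–C bond formation is robust, needs no organometallic addition at a crowded carbon, and has no regiochemical question because A6 is symmetric; in reliability of the bond-forming event it is better than the congested carbonyl addition of the chosen plan (step 8).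
- Weak points: A7 contains none of the three stereocentres of the top unit. The lactone must be converted into a 2-aryl flavan, and C2, C3 and C4 must all be set afterwards on a 4-aryl coumarin. Its free phenols need protection after the event, strong acid meets benzyl ethers, and A5 itself requires selective acylation of C8. The strategy is also silent on the middle-to-bottom bond.
- Comparison: the chosen plan makes both interflavan bonds and all eight stereocentres in fourteen steps; the coumarin road would need many more for one unit.

Key step: step 10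

Remark on the chemistry: the sense of induction of the chiral acid at C2 of this substrate cannot be read from the structure. The route is written for the enantiomer of the acid that gives 15, to be identified in a trial run. Compounds 6 and 9 are taken as purchased.

**Route**

Step 1
Reactants: 1 (+)-catechin
Product: 2 5,7,3',4'-tetra-O-benzyl-(+)-catechin
Conditions: BnBr (4.4 equiv), K2CO3, DMF, 0 °C → rt
Reagents that add atoms: benzyl bromide, BrCc1ccccc1
Why: Williamson ether synthesis; carbonate deprotonates the four phenols but not the secondary 3-hydroxyl, and the mild base leaves C2 and C3 untouched.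

Step 2
Reactants: 2 5,7,3',4'-tetra-O-benzyl-(+)-catechin
Product: 3 3,5,7,3',4'-penta-O-benzyl-(+)-catechin
Conditions: NaH, BnBr, n-Bu4NI (cat.), DMF, 0 °C → rt
Reagents that add atoms: benzyl bromide, BrCc1ccccc1
Why: Williamson etherification of the secondary alkoxide; with all phenols capped no phenoxide can open ring C, so the (2R,3S) configuration is kept.

Step 3
Reactants: 3 3,5,7,3',4'-penta-O-benzyl-(+)-catechin
Product: 4 8-bromo-3,5,7,3',4'-penta-O-benzyl-(+)-catechin
Conditions: NBS (1.0 equiv), CH2Cl2, −40 → 0 °C
Reagents that add atoms: N-bromosuccinimide, O=C1CCC(=O)N1Br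
Why: Electrophilic aromatic bromination; in benzylated catechins C8 is the most nucleophilic position of ring A, so one equivalent should give the 8-bromide, which blocks this site until the last step.

Step 4
Reactants: 4 8-bromo-3,5,7,3',4'-penta-O-benzyl-(+)-catechin
Product: 5 8-bromo-6-iodo-3,5,7,3',4'-penta-O-benzyl-(+)-catechin
Conditions: NIS (1.1 equiv), CF3CO2H (cat.), CH2Cl2/MeCN, 0 °C → rt, dark
Reagents that add atoms: N-iodosuccinimide, O=C1CCC(=O)N1I
Why: Electrophilic aromatic iodination at C6, the only free position of the trioxygenated ring A; the catechol-type ring B is much less activated.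

Step 5
Reactants: 6 2,4,6-trihydroxyacetophenone
Product: 7 1-[2,4-bis(benzyloxy)-6-hydroxyphenyl]ethanone
Conditions: BnBr (2.1 equiv), K2CO3, DMF, rt
Reagents that add atoms: benzyl bromide, BrCc1ccccc1
Why: Williamson etherification; a hydroxyl hydrogen-bonded to the acetyl carbonyl is the least nucleophilic, so two equivalents should stop at the dibenzyl ether with one ortho hydroxyl free.

Step 6
Reactants: 7 1-[2,4-bis(benzyloxy)-6-hydroxyphenyl]ethanone
Product: 8 1-[2-(allyloxy)-4,6-bis(benzyloxy)phenyl]ethanone
Conditions: allyl bromide, K2CO3, DMF, 60 °C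
Reagents that add atoms: allyl bromide, C=CCBr
Why: Williamson etherification of the chelated phenol under mild heating; allyl is chosen because it survives base and organometallic reagents and is later removed without acid.

Step 7
Reactants: 8 1-[2-(allyloxy)-4,6-bis(benzyloxy)phenyl]ethanone; 9 3,4-bis(benzyloxy)benzaldehyde
Product: 10 (E)-1-[2-(allyloxy)-4,6-bis(benzyloxy)phenyl]-3-[3,4-bis(benzyloxy)phenyl]prop-2-en-1-one
Conditions: KOH (50% aq.), EtOH/THF, rt
Reagents that add atoms: none
Why: Claisen–Schmidt condensation of a methyl ketone with a non-enolisable aldehyde; dehydration gives the conjugated (E)-enone as the stable isomer, and with no free ortho hydroxyl the chalcone cannot close to a flavanone.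

Step 8
Reactants: 5 8-bromo-6-iodo-3,5,7,3',4'-penta-O-benzyl-(+)-catechin; 10 (E)-1-[2-(allyloxy)-4,6-bis(benzyloxy)phenyl]-3-[3,4-bis(benzyloxy)phenyl]prop-2-en-1-one
Product: 13 (E)-1-[2-(allyloxy)-4,6-bis(benzyloxy)phenyl]-3-[3,4-bis(benzyloxy)phenyl]-1-(8-bromo-penta-O-benzylcatechin-6-yl)prop-2-en-1-ol (both carbinol epimers), via C6-lithio arene 11 (not isolated), via C6-dichlorocerium arene 12 (not isolated)
Conditions: 5, n-BuLi (1.05 equiv), THF, −78 °C; CeCl3, −78 °C; then 10, −78 → −40 °C; aq. NaHCO3
Reagents that add atoms: none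
Why: Iodine–lithium exchange is much faster than bromine–lithium exchange at −78 °C, so only C6 is metalated; the weakly basic, oxophilic arylcerium reagent then adds to the carbonyl carbon of the non-enolisable chalcone instead of its β-carbon (organocerium 1,2-addition). The new carbinol centre forms as both epimers, which does not matter because it is planarised in step 10.

Step 9
Reactants: 13 (E)-1-[2-(allyloxy)-4,6-bis(benzyloxy)phenyl]-3-[3,4-bis(benzyloxy)phenyl]-1-(8-bromo-penta-O-benzylcatechin-6-yl)prop-2-en-1-ol
Product: 14 (E)-1-[2,4-bis(benzyloxy)-6-hydroxyphenyl]-3-[3,4-bis(benzyloxy)phenyl]-1-(8-bromo-penta-O-benzylcatechin-6-yl)prop-2-en-1-ol (both carbinol epimers)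
Conditions: Pd(PPh3)4 (5 mol %), morpholine (10 equiv), THF, rt; filtration through basic alumina
Reagents that add atoms: none
Why: Tsuji–Trost deallylation; zerovalent palladium ionises the aryl allyl ether and morpholine traps the allyl fragment under neutral to basic conditions, which spare the acid-labile carbinol, the benzyl ethers and the hindered aryl bromide. Compound 14 is kept away from acid and used at once.

Step 10
Reactants: 14 (E)-1-[2,4-bis(benzyloxy)-6-hydroxyphenyl]-3-[3,4-bis(benzyloxy)phenyl]-1-(8-bromo-penta-O-benzylcatechin-6-yl)prop-2-en-1-ol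
Product: 15 (2S)-5,7-bis(benzyloxy)-2-[3,4-bis(benzyloxy)phenyl]-4-(8-bromo-penta-O-benzylcatechin-6-yl)-2H-chromene (nonabenzyl 4-aryl-flav-3-ene; C2 has the spatial arrangement of C2 in catechin)
Conditions: 3,3'-bis(2,4,6-triisopropylphenyl)-1,1'-binaphthyl-2,2'-diyl N-(trifluoromethylsulfonyl)phosphoramide (10 mol %, the enantiomer that gives the (2S)-chromene), toluene, −78 °C; Et3N, −78 °C
Reagents that add atoms: none
Why: The N-triflylphosphoramide, far more acidic than a phosphoric acid, protonates the tertiary hydroxyl of either epimer of 14 and water leaves, giving a 1,1,3-triarylallyl cation that is also the O-protonated form of a vinylogous o-quinone methide and stays paired with the chiral phosphoramide anion. The phenolic hydroxyl, hydrogen-bonded to that anion, adds to the styryl terminus and forms O1–C2, closing ring C of the middle unit as a 2H-chromene; counted on the allyl cation this is a 6-endo-trig closure, and it becomes an oxa-6π electrocyclisation if the phenol proton is passed to the anion first. The closest known reaction type is the chiral N-triflylphosphoramide-catalysed intramolecular allylic substitution of 2-(1-aryl-1-hydroxyallyl)phenols to 2,4-diaryl-2H-chromenes. C2 is the only new stereocentre and is set by the chiral anion, which covers one face of the planar terminus in the contact ion pair; the stereocentres of the bottom unit are several bonds away and the carbinol centre is erased on ionisation. The step needs one enantioface at C2, attack by oxygen and not carbon, and no return of the product to the cation; the substrate secures the second point because ring A offers a single free hydroxyl next to C4a, the other aryl group on C4 has only benzyl ethers, and every ortho position of both C4 aryl groups is substituted, so Friedel–Crafts closure to an indene is blocked. A non-polar solvent and −78 °C should keep the ion pair tight and suppress uncatalysed closure, and the amine quench at low temperature guards against acid-induced reopening at C2.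

Step 11
Reactants: 15 (2S)-5,7-bis(benzyloxy)-2-[3,4-bis(benzyloxy)phenyl]-4-(8-bromo-penta-O-benzylcatechin-6-yl)-2H-chromene
Product: 17 5,7,3',4'-tetra-O-benzylcatechin-(4α→6)-8-bromo-penta-O-benzylcatechin (middle unit 2,3-trans-3,4-trans with free 3-hydroxyl), via C3-borane adduct 16 (not isolated)
Conditions: BH3·SMe2, THF, 0 °C → rt; then NaOH (aq.), H2O2, 0 °C → rt
Reagents that add atoms: hydrogen peroxide, OO
Why: Hydroboration–oxidation; boron adds to the less substituted C3 and hydrogen to the diaryl-substituted C4 in one syn addition on the face opposite to the C2 aryl group, and oxidation proceeds with retention. The 3-hydroxyl therefore ends trans to the C2 aryl group and the C4 aryl group trans to the hydroxyl, as in catechin extension units; benzyl ethers and the aryl bromide are inert to borane and alkaline peroxide.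

Step 12
Reactants: 4 8-bromo-3,5,7,3',4'-penta-O-benzyl-(+)-catechin
Product: 18 8-bromo-4-(2-ethoxyethoxy)-3,5,7,3',4'-penta-O-benzylcatechin (C2 and C3 as in catechin; 4-alkoxy group trans to the C2 aryl group)
Conditions: DDQ (2 equiv), 2-ethoxyethanol, CH2Cl2, rt
Reagents that add atoms: 2-ethoxyethanol, CCOCCO
Why: Benzylic oxidation; DDQ abstracts hydride from C4, which is activated by the ring A oxygens, and the alcohol traps the cation on the face away from the C2 aryl group. The C4 configuration is of no consequence because the group leaves again in step 13.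

Step 13
Reactants: 17 5,7,3',4'-tetra-O-benzylcatechin-(4α→6)-8-bromo-penta-O-benzylcatechin; 18 8-bromo-4-(2-ethoxyethoxy)-3,5,7,3',4'-penta-O-benzylcatechin
Product: 19 8-bromo-penta-O-benzylcatechin-(4α→8)-5,7,3',4'-tetra-O-benzylcatechin-(4α→6)-8-bromo-penta-O-benzylcatechin
Conditions: TMSOTf (cat.), 4 Å molecular sieves, CH2Cl2, −78 °C; Et3N
Reagents that add atoms: none
Why: Friedel–Crafts-type capture of a flavan C4 cation by an arene; the cation from 18 is attacked anti to its 3-benzyloxy group, which sets the top C4 centre 3,4-trans. C8 of the middle unit is the expected site because the bottom unit has no free ring A position and middle C6 lies between two benzyloxy groups next to the crowded C4. The C8 bromine of 18 stops self-condensation and limits chain growth, so near-equimolar amounts should suffice.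

Step 14
Reactants: 19 8-bromo-penta-O-benzylcatechin-(4α→8)-5,7,3',4'-tetra-O-benzylcatechin-(4α→6)-8-bromo-penta-O-benzylcatechin
Product: 20 catechin-(4α→8)-catechin-(4α→6)-catechin (CNP0178679.4)
Conditions: H2 (1 atm), Pd(OH)2/C, Et3N, THF/MeOH/H2O, rt
Reagents that add atoms: none
Why: Catalytic hydrogenolysis cleaves the fourteen benzyl ethers and reduces both aryl C–Br bonds in one neutral operation; triethylamine takes up the hydrogen bromide so that the acid-labile interflavan bonds and the stereocentres are not put at risk.

**Compound list**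

1 | (+)-catechin | O[C@H]1Cc2c(O)cc(O)cc2O[C@@H]1c1ccc(O)c(O)c1 | starting material
2 | 5,7,3',4'-tetra-O-benzyl-(+)-catechin | O[C@H]1Cc2c(OCc3ccccc3)cc(OCc3ccccc3)cc2O[C@@H]1c1ccc(OCc2ccccc2)c(OCc2ccccc2)c1 | intermediate
3 | 3,5,7,3',4'-penta-O-benzyl-(+)-catechin | c1ccccc1CO[C@H]1Cc2c(OCc3ccccc3)cc(OCc3ccccc3)cc2O[C@@H]1c1ccc(OCc2ccccc2)c(OCc2ccccc2)c1 | intermediate
4 | 8-bromo-3,5,7,3',4'-penta-O-benzyl-(+)-catechin | c1ccccc1CO[C@H]1Cc2c(OCc3ccccc3)cc(OCc3ccccc3)c(Br)c2O[C@@H]1c1ccc(OCc2ccccc2)c(OCc2ccccc2)c1 | intermediate
5 | 8-bromo-6-iodo-3,5,7,3',4'-penta-O-benzyl-(+)-catechin | c1ccccc1CO[C@H]1Cc2c(OCc3ccccc3)c(I)c(OCc3ccccc3)c(Br)c2O[C@@H]1c1ccc(OCc2ccccc2)c(OCc2ccccc2)c1 | intermediate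
6 | 2,4,6-trihydroxyacetophenone | CC(=O)c1c(O)cc(O)cc1O | starting material
7 | 1-[2,4-bis(benzyloxy)-6-hydroxyphenyl]ethanone | CC(=O)c1c(O)cc(OCc2ccccc2)cc1OCc1ccccc1 | intermediate
8 | 1-[2-(allyloxy)-4,6-bis(benzyloxy)phenyl]ethanone | CC(=O)c1c(OCC=C)cc(OCc2ccccc2)cc1OCc1ccccc1 | intermediate
9 | 3,4-bis(benzyloxy)benzaldehyde | O=Cc1ccc(OCc2ccccc2)c(OCc2ccccc2)c1 | starting material
10 | (E)-1-[2-(allyloxy)-4,6-bis(benzyloxy)phenyl]-3-[3,4-bis(benzyloxy)phenyl]prop-2-en-1-one | C=CCOc1cc(OCc2ccccc2)cc(OCc2ccccc2)c1C(=O)/C=C/c1ccc(OCc2ccccc2)c(OCc2ccccc2)c1 | intermediate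
11 | 8-bromo-6-lithio-penta-O-benzylcatechin | c1ccccc1CO[C@H]1Cc2c(OCc3ccccc3)c([Li])c(OCc3ccccc3)c(Br)c2O[C@@H]1c1ccc(OCc2ccccc2)c(OCc2ccccc2)c1 | intermediate (not isolated)
12 | 8-bromo-6-(dichlorocerio)-penta-O-benzylcatechin | c1ccccc1CO[C@H]1Cc2c(OCc3ccccc3)c([Ce](Cl)Cl)c(OCc3ccccc3)c(Br)c2O[C@@H]1c1ccc(OCc2ccccc2)c(OCc2ccccc2)c1 | intermediate (not isolated)
13 | (E)-1-[2-(allyloxy)-4,6-bis(benzyloxy)phenyl]-3-[3,4-bis(benzyloxy)phenyl]-1-(8-bromo-penta-O-benzylcatechin-6-yl)prop-2-en-1-ol, both carbinol epimers | OC(/C=C/c1ccc(OCc2ccccc2)c(OCc2ccccc2)c1)(c1c(OCC=C)cc(OCc2ccccc2)cc1OCc1ccccc1)c1c(OCc2ccccc2)c(Br)c2c(c1OCc1ccccc1)C[C@H](OCc1ccccc1)[C@@H](c1ccc(OCc3ccccc3)c(OCc3ccccc3)c1)O2 | intermediate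
14 | (E)-1-[2,4-bis(benzyloxy)-6-hydroxyphenyl]-3-[3,4-bis(benzyloxy)phenyl]-1-(8-bromo-penta-O-benzylcatechin-6-yl)prop-2-en-1-ol, both carbinol epimers | OC(/C=C/c1ccc(OCc2ccccc2)c(OCc2ccccc2)c1)(c1c(O)cc(OCc2ccccc2)cc1OCc1ccccc1)c1c(OCc2ccccc2)c(Br)c2c(c1OCc1ccccc1)C[C@H](OCc1ccccc1)[C@@H](c1ccc(OCc3ccccc3)c(OCc3ccccc3)c1)O2 | intermediate
15 | (2S)-5,7-bis(benzyloxy)-2-[3,4-bis(benzyloxy)phenyl]-4-(8-bromo-penta-O-benzylcatechin-6-yl)-2H-chromene | c1ccccc1COc1cc(OCc3ccccc3)c2c(c1)O[C@H](c1ccc(OCc3ccccc3)c(OCc3ccccc3)c1)C=C2c1c(OCc3ccccc3)c(Br)c2c(c1OCc3ccccc3)C[C@H](OCc3ccccc3)[C@@H](c1ccc(OCc3ccccc3)c(OCc3ccccc3)c1)O2 | intermediate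
16 | C3-borane adduct of 15 (boron trans to the C2 aryl group, C4 hydrogen syn to boron) | c1ccccc1COc1cc(OCc3ccccc3)c2c(c1)O[C@H](c1ccc(OCc3ccccc3)c(OCc3ccccc3)c1)[C@@H](B)[C@@H]2c1c(OCc3ccccc3)c(Br)c2c(c1OCc3ccccc3)C[C@H](OCc3ccccc3)[C@@H](c1ccc(OCc3ccccc3)c(OCc3ccccc3)c1)O2 | intermediate (not isolated)
17 | 5,7,3',4'-tetra-O-benzylcatechin-(4α→6)-8-bromo-penta-O-benzylcatechin | c1ccccc1COc1cc(OCc3ccccc3)c2c(c1)O[C@H](c1ccc(OCc3ccccc3)c(OCc3ccccc3)c1)[C@@H](O)[C@@H]2c1c(OCc3ccccc3)c(Br)c2c(c1OCc3ccccc3)C[C@H](OCc3ccccc3)[C@@H](c1ccc(OCc3ccccc3)c(OCc3ccccc3)c1)O2 | intermediate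
18 | 8-bromo-4-(2-ethoxyethoxy)-3,5,7,3',4'-penta-O-benzylcatechin (4-alkoxy trans to the C2 aryl group) | CCOCCO[C@@H]1[C@H](OCc2ccccc2)[C@@H](c2ccc(OCc3ccccc3)c(OCc3ccccc3)c2)Oc2c(Br)c(OCc3ccccc3)cc(OCc3ccccc3)c21 | intermediate
19 | 8-bromo-penta-O-benzylcatechin-(4α→8)-5,7,3',4'-tetra-O-benzylcatechin-(4α→6)-8-bromo-penta-O-benzylcatechin | c1ccccc1COc1cc(OCc3ccccc3)c2c(c1Br)O[C@H](c1ccc(OCc3ccccc3)c(OCc3ccccc3)c1)[C@@H](OCc1ccccc1)[C@@H]2c1c(OCc3ccccc3)cc(OCc3ccccc3)c2c1O[C@H](c1ccc(OCc3ccccc3)c(OCc3ccccc3)c1)[C@@H](O)[C@@H]2c1c(OCc3ccccc3)c(Br)c2c(c1OCc3ccccc3)C[C@H](OCc3ccccc3)[C@@H](c1ccc(OCc3ccccc3)c(OCc3ccccc3)c1)O2 | intermediate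
20 | catechin-(4α→8)-catechin-(4α→6)-catechin (CNP0178679.4) | Oc1cc(O)c2c(c1)O[C@H](c1ccc(O)c(O)c1)[C@@H](O)[C@@H]2c1c(O)cc(O)c2c1O[C@H](c1ccc(O)c(O)c1)[C@@H](O)[C@@H]2c1c(O)cc2c(c1O)C[C@H](O)[C@@H](c1ccc(O)c(O)c1)O2 | target

**Step count and risks**

Total step count: 14. Longest linear sequence: 10 steps (steps 1, 2, 3, 4, 8, 9, 10, 11, 13 and 14, from 1 to 20).

Step 10 (key step). The most likely failure is poor facial discrimination at C2. The cation carries three donor aryl groups and may be long-lived enough to loosen the ion pair, uncatalysed closure on handling of 14 would add unselective product, and acid-induced reopening of 15 would erode the ratio afterwards. Slow rotation about the C4–aryl bond of 15 may also produce rotamers that complicate analysis, though this has no stereochemical consequence once C4 becomes sp3. The fallback sets out from 5 (through 12) and comes back at 15, with C2 set on a monomer by a metal catalyst instead of an ion pair: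
- Purchased 5,7-dihydroxy-4H-chromen-4-one F1 is benzylated (BnBr, K2CO3, DMF, 80 °C) to 5,7-bis(benzyloxy)-4H-chromen-4-one F2.
- Enantioselective conjugate addition of [3,4-bis(benzyloxy)phenyl]boronic acid F3 to F2, under Pd(OCOCF3)2 and a chiral 4-tert-butyl-2-(pyridin-2-yl)-4,5-dihydrooxazole ligand (the enantiomer that delivers the 2S product), should give (2S)-5,7-bis(benzyloxy)-2-[3,4-bis(benzyloxy)phenyl]chroman-4-one F4.
- The arylcerium reagent 12 adds to the C4 carbonyl of F4, which has no conjugate position; its low basicity should spare the enolisable C3 and hence C2. This gives 5,7-bis(benzyloxy)-2-[3,4-bis(benzyloxy)phenyl]-4-(8-bromo-penta-O-benzylcatechin-6-yl)chroman-4-ol F5.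
- Dehydration of F5 with catalytic pyridinium p-toluenesulfonate forms the C3=C4 double bond and gives 15.

Step 8. The most likely failure is conjugate addition or no addition at all, because the carbonyl is flanked by a 2,6-dioxygenated aryl group and the nucleophile is itself 2,6-dioxygenated; halogen–metal scrambling between C6 and C8 is a lesser concern. The fallback sets out from 5 (through 11) and comes back at 13, dividing the congestion over two easier bond formations:
- Purchased 2,4,6-trihydroxybenzaldehyde F6 is dibenzylated (BnBr, K2CO3) to 2-hydroxy-4,6-bis(benzyloxy)benzaldehyde F7 and allylated (allyl bromide, K2CO3) to 2-(allyloxy)-4,6-bis(benzyloxy)benzaldehyde F8.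
- Aryllithium 11 adds to the aldehyde F8 to give [2-(allyloxy)-4,6-bis(benzyloxy)phenyl](8-bromo-penta-O-benzylcatechin-6-yl)methanol F9, which MnO2 oxidises to the diaryl ketone [2-(allyloxy)-4,6-bis(benzyloxy)phenyl](8-bromo-penta-O-benzylcatechin-6-yl)methanone F10.
- Aldehyde 9 is converted by Takai olefination (CrCl2, CHI3, THF) into 1,2-bis(benzyloxy)-4-[(E)-2-iodovinyl]benzene F11. Iodine–lithium exchange with t-BuLi at −78 °C and transmetalation with CeCl3 give a slim vinyl nucleophile that adds to F10, which has no conjugate position, and gives 13.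

Step 11. The most likely failure is sluggish or incomplete hydroboration: both faces of C4 are flanked by ortho benzyloxy groups of the perpendicular aryl ring, and prolonged reaction could also weaken facial discrimination by the C2 aryl group. The C4–H bond must be delivered syn to the C3–O bond, which only a concerted hydroboration does, so the fallback gives up the de novo middle unit and makes the C4–aryl bond last. It sets out from 2 and 4 and comes back at 17:
- Compound 2 is oxidised with DDQ in the presence of 2-ethoxyethanol to 5,7,3',4'-tetra-O-benzyl-4-(2-ethoxyethoxy)catechin F12 (free 3-hydroxyl).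
- F12 is ionised with TMSOTf at −78 °C in the presence of an excess of 4. C6 is the only free ring A position of 4 and attack occurs anti to the 3-hydroxyl, so the product is 17.
- The price is the excess of 4 needed to outrun self-condensation of F12.

**Further compounds**

F1 | step 10 | 5,7-dihydroxy-4H-chromen-4-one (purchased) | O=c1ccoc2cc(O)cc(O)c12
F2 | step 10 | 5,7-bis(benzyloxy)-4H-chromen-4-one | O=c1ccoc2cc(OCc3ccccc3)cc(OCc3ccccc3)c12
F3 | step 10 | [3,4-bis(benzyloxy)phenyl]boronic acid (purchased) | OB(O)c1ccc(OCc2ccccc2)c(OCc2ccccc2)c1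
F4 | step 10 | (2S)-5,7-bis(benzyloxy)-2-[3,4-bis(benzyloxy)phenyl]chroman-4-one | O=C1C[C@@H](c2ccc(OCc3ccccc3)c(OCc3ccccc3)c2)Oc2cc(OCc3ccccc3)cc(OCc3ccccc3)c12
F5 | step 10 | 5,7-bis(benzyloxy)-2-[3,4-bis(benzyloxy)phenyl]-4-(8-bromo-penta-O-benzylcatechin-6-yl)chroman-4-ol (2S; C4 either epimer) | OC1(c3c(OCc5ccccc5)c(Br)c4c(c3OCc3ccccc3)C[C@H](OCc3ccccc3)[C@@H](c3ccc(OCc5ccccc5)c(OCc5ccccc5)c3)O4)C[C@@H](c2ccc(OCc3ccccc3)c(OCc3ccccc3)c2)Oc2cc(OCc3ccccc3)cc(OCc3ccccc3)c12
F6 | step 8 | 2,4,6-trihydroxybenzaldehyde (purchased) | O=Cc1c(O)cc(O)cc1O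
F7 | step 8 | 2-hydroxy-4,6-bis(benzyloxy)benzaldehyde | O=Cc1c(O)cc(OCc2ccccc2)cc1OCc1ccccc1
F8 | step 8 | 2-(allyloxy)-4,6-bis(benzyloxy)benzaldehyde | O=Cc1c(OCC=C)cc(OCc2ccccc2)cc1OCc1ccccc1
F9 | step 8 | [2-(allyloxy)-4,6-bis(benzyloxy)phenyl](8-bromo-penta-O-benzylcatechin-6-yl)methanol (both carbinol epimers) | OC(c1c(OCC=C)cc(OCc2ccccc2)cc1OCc1ccccc1)c1c(OCc2ccccc2)c(Br)c2c(c1OCc1ccccc1)C[C@H](OCc1ccccc1)[C@@H](c1ccc(OCc3ccccc3)c(OCc3ccccc3)c1)O2
F10 | step 8 | [2-(allyloxy)-4,6-bis(benzyloxy)phenyl](8-bromo-penta-O-benzylcatechin-6-yl)methanone | O=C(c1c(OCC=C)cc(OCc2ccccc2)cc1OCc1ccccc1)c1c(OCc2ccccc2)c(Br)c2c(c1OCc1ccccc1)C[C@H](OCc1ccccc1)[C@@H](c1ccc(OCc3ccccc3)c(OCc3ccccc3)c1)O2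
F11 | step 8 | 1,2-bis(benzyloxy)-4-[(E)-2-iodovinyl]benzene | I/C=C/c1ccc(OCc2ccccc2)c(OCc2ccccc2)c1
F12 | step 11 | 5,7,3',4'-tetra-O-benzyl-4-(2-ethoxyethoxy)catechin (4-alkoxy trans to the C2 aryl group, free 3-hydroxyl) | CCOCCO[C@@H]1[C@H](O)[C@@H](c2ccc(OCc3ccccc3)c(OCc3ccccc3)c2)Oc2cc(OCc3ccccc3)cc(OCc3ccccc3)c21
A1 | alternative 1 | bis(4-aryl-flav-3-ene), tridecabenzyl ether | c1ccccc1COc1cc(OCc3ccccc3)c2c(c1)O[C@H](c1ccc(OCc3ccccc3)c(OCc3ccccc3)c1)C=C2c1c(OCc3ccccc3)cc(OCc3ccccc3)c2c1O[C@H](c1ccc(OCc3ccccc3)c(OCc3ccccc3)c1)C=C2c1c(OCc3ccccc3)cc2c(c1OCc3ccccc3)C[C@H](OCc3ccccc3)[C@@H](c1ccc(OCc3ccccc3)c(OCc3ccccc3)c1)O2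
A2 | alternative 1 | tridecabenzyl trimer with free 3-hydroxyls in the top and middle units | c1ccccc1COc1cc(OCc3ccccc3)c2c(c1)O[C@H](c1ccc(OCc3ccccc3)c(OCc3ccccc3)c1)[C@@H](O)[C@@H]2c1c(OCc3ccccc3)cc(OCc3ccccc3)c2c1O[C@H](c1ccc(OCc3ccccc3)c(OCc3ccccc3)c1)[C@@H](O)[C@@H]2c1c(OCc3ccccc3)cc2c(c1OCc3ccccc3)C[C@H](OCc3ccccc3)[C@@H](c1ccc(OCc3ccccc3)c(OCc3ccccc3)c1)O2
A3 | alternative 2 | epoxy aryl ether of the top–middle dimer on a 3,5-bis(benzyloxy)phenyl ring | c1ccccc1COc1cc(OCc3ccccc3)c2c(c1)O[C@H](c1ccc(OCc3ccccc3)c(OCc3ccccc3)c1)[C@@H](OCc3ccccc3)[C@@H]2c1c(OCc3ccccc3)cc(OCc3ccccc3)c2c1O[C@H](c1ccc(OCc3ccccc3)c(OCc3ccccc3)c1)[C@@H](OCc3ccccc3)[C@@H]2c1c(OCc3ccccc3)cc(O[C@H](c2ccc(OCc3ccccc3)c(OCc3ccccc3)c2)[C@@H]2CO2)cc1OCc1ccccc1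
A4 | alternative 2 | tetradecabenzyl trimer with free 3-hydroxyl in the bottom unit | c1ccccc1COc1cc(OCc3ccccc3)c2c(c1)O[C@H](c1ccc(OCc3ccccc3)c(OCc3ccccc3)c1)[C@@H](OCc3ccccc3)[C@@H]2c1c(OCc3ccccc3)cc(OCc3ccccc3)c2c1O[C@H](c1ccc(OCc3ccccc3)c(OCc3ccccc3)c1)[C@@H](OCc3ccccc3)[C@@H]2c1c(OCc3ccccc3)cc2c(c1OCc3ccccc3)C[C@H](O)[C@@H](c1ccc(OCc3ccccc3)c(OCc3ccccc3)c1)O2
A5 | alternative 3 | ethyl 3-oxo-3-(penta-O-benzylcatechin-8-yl)propanoate | CCOC(=O)CC(=O)c1c(OCc3ccccc3)cc(OCc3ccccc3)c2c1O[C@H](c1ccc(OCc3ccccc3)c(OCc3ccccc3)c1)[C@@H](OCc3ccccc3)C2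
A6 | alternative 3 | phloroglucinol | Oc1cc(O)cc(O)c1
A7 | alternative 3 | 5,7-dihydroxy-4-(penta-O-benzylcatechin-8-yl)coumarin | Oc1cc(O)c2c(c1)OC(=O)C=C2c1c(OCc3ccccc3)cc(OCc3ccccc3)c2c1O[C@H](c1ccc(OCc3ccccc3)c(OCc3ccccc3)c1)[C@@H](OCc3ccccc3)C2
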